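**Plan**

1. Locants are those of bicyclo[5.3.0]decane: C1 = methyl-bearing fusion carbon, C2 = CH–OAc, C3/C4 = oxirane, C6 = CH–O-acyl, C7 = fusion CH, C8 = C(OH)iPr. Retrosynthesis removes both esters and the oxirane oxygen, cuts C4–CH3, then opens the cyclopentane at C8–C9.
2. The resulting 2-(2-iodoethyl)-3-isobutyrylcycloheptanone is cut at C7–C8 and C1–C10 to (S)-4-silyloxy-2-methylcyclohept-2-enone, an alkenyl metal and allyl iodide; the enone comes from cyclohepta-1,3-diene.
3. Forward: the seven-membered ring is bought, both fusion substituents are placed trans on it in one three-component operation, the cyclopentane is closed last, then the C2–C4 oxidation pattern and the esters follow.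
4. Feature used: C8, the only functionalised carbon of the cyclopentane, is a tertiary carbinol flanked by the fusion CH (C7) and a CH2 (C9) that is tethered through C10 to the quaternary C1. A ketone on C7 and a CH2–I arm on C1 therefore close by a 5-exo samarium Barbier addition that makes C8 and the ring together.
5. Stereochemistry: C6 from a catalytic enantioselective Kornblum–DeLaMare desymmetrisation; C7 anti to C6–OSi (conjugate addition); C1 anti to C7 (allylation), giving the trans fusion; C8 in the key step; C2 by CBS reduction; C3/C4 by OH-directed epoxidation.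

Key step: step 9

Remark: the oxirane is treated as a functional group (an oxidised C3=C4 bond) and is introduced after the carbon skeleton is complete.
Naming: in the bicyclic compounds β is the face of the C1 methyl group; 7αH with 1β-methyl means a trans ring fusion.

**Step 1**
Reactants: 1 cyclohepta-1,3-diene
Product: 2 6,7-dioxabicyclo[3.2.2]non-8-ene
Conditions: O2, hν, tetraphenylporphyrin (cat.), CH2Cl2, 0 °C
Reagents that add atoms: dioxygen, O=O
Why: Sensitised singlet oxygen adds to the s-cis ring diene in a [4+2] cycloaddition, and the cis peroxide bridge makes 2 a meso compound.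

**Step 2**
Reactants: 2 6,7-dioxabicyclo[3.2.2]non-8-ene
Product: 3 (S)-4-hydroxycyclohept-2-en-1-one
Conditions: 9-O-acetylcupreidine-type cinchona catalyst (5 mol %, pseudoenantiomer chosen for the (S)-product), CH2Cl2, rt
Reagents that add atoms: none
Why: Enantioselective Kornblum–DeLaMare rearrangement, in which the chiral amine base removes one of the two enantiotopic C–H bonds next to the peroxide with O–O cleavage, so the catalyst sets the (S)-carbinol centre as precedented for meso bicyclic endoperoxides.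

**Step 3**
Reactants: 3 (S)-4-hydroxycyclohept-2-en-1-one
Product: 4 (S)-4-[(tert-butyldimethylsilyl)oxy]cyclohept-2-en-1-one
Conditions: TBSCl, imidazole, DMF, rt
Reagents that add atoms: tert-butyldimethylsilyl chloride, CC(C)(C)[Si](C)(C)Cl
Why: Standard silylation of the secondary alcohol; the bulky silyl ether later shields one face of the enone.

**Step 4**
Reactants: 4 (S)-4-[(tert-butyldimethylsilyl)oxy]cyclohept-2-en-1-one
Product: 5 (S)-4-[(tert-butyldimethylsilyl)oxy]-2-iodocyclohept-2-en-1-one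
Conditions: I2, pyridine, CH2Cl2, 0 °C → rt
Reagents that add atoms: iodine, II
Why: α-Iodination of the cyclic enone by the pyridine-mediated addition/iodination/elimination sequence (Baylis–Hillman-type mechanism), which leaves the γ-silyloxy centre untouched.

**Step 5**
Reactants: 5 (S)-4-[(tert-butyldimethylsilyl)oxy]-2-iodocyclohept-2-en-1-one
Product: 6 (S)-4-[(tert-butyldimethylsilyl)oxy]-2-methylcyclohept-2-en-1-one
Conditions: Me4Sn, Pd2(dba)3 (cat.), AsPh3, CuI (cat.), NMP, 60 °C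
Reagents that add atoms: tetramethylstannane, C[Sn](C)(C)C
Why: Stille coupling of the α-iodoenone installs the α-methyl group that becomes the angular methyl.

**Step 6**
Reactants: 6 (S)-4-[(tert-butyldimethylsilyl)oxy]-2-methylcyclohept-2-en-1-one; 7 2-bromo-3-methylbut-1-ene; 8 3-iodoprop-1-ene (allyl iodide)
Product: 10 (2S,3S,4S)-2-allyl-4-[(tert-butyldimethylsilyl)oxy]-2-methyl-3-(3-methylbut-1-en-2-yl)cycloheptan-1-one, via magnesium enolate 9 (not isolated)
Conditions: 7, Mg, THF; CuBr·SMe2 (20 mol %), THF, −78 → −40 °C, then 6; then HMPA, 8, −40 → 0 °C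
Reagents that add atoms: none
Why: Copper-catalysed 1,4-addition of the alkenyl Grignard reagent should occur anti to the γ-silyloxy group, and the regiodefined enolate 9 should be C-allylated anti to the new β-substituent (three-component enone coupling of the prostaglandin type), setting the two future fusion carbons trans in one pot.

**Step 7**
Reactants: 10 (2S,3S,4S)-2-allyl-4-[(tert-butyldimethylsilyl)oxy]-2-methyl-3-(3-methylbut-1-en-2-yl)cycloheptan-1-one
Product: 12 (2S,3S,4S)-4-[(tert-butyldimethylsilyl)oxy]-2-(2-hydroxyethyl)-2-methyl-3-(2-methylpropanoyl)cycloheptan-1-one, via keto aldehyde 11 (not isolated)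
Conditions: O3, CH2Cl2/MeOH, −78 °C; Me2S; then NaBH(OAc)3, AcOH (cat.), CH2Cl2, 0 °C → rt
Reagents that add atoms: ozone, [O-][O+]=O
Why: Ozonolysis cleaves both the 1,1-disubstituted and the terminal alkene, revealing the isobutyryl ketone and the C9 aldehyde, and NaBH(OAc)3 should reduce only the aldehyde beside the two hindered ketones.

**Step 8**
Reactants: 12 (2S,3S,4S)-4-[(tert-butyldimethylsilyl)oxy]-2-(2-hydroxyethyl)-2-methyl-3-(2-methylpropanoyl)cycloheptan-1-one
Product: 13 (2S,3S,4S)-4-[(tert-butyldimethylsilyl)oxy]-2-(2-iodoethyl)-2-methyl-3-(2-methylpropanoyl)cycloheptan-1-one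
Conditions: I2, PPh3, imidazole, CH2Cl2, 0 °C
Reagents that add atoms: iodine, II
Why: Appel iodination of the primary alcohol (through the open form of any lactol) under near-neutral conditions that should leave the β-silyloxy ketone and its α-stereocentre untouched.

**Step 9**
Reactants: 13 (2S,3S,4S)-4-[(tert-butyldimethylsilyl)oxy]-2-(2-iodoethyl)-2-methyl-3-(2-methylpropanoyl)cycloheptan-1-one
Product: 14 6α-[(tert-butyldimethylsilyl)oxy]-8β-hydroxy-1β-methyl-8α-(propan-2-yl)-7αH-bicyclo[5.3.0]decan-2-one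
Conditions: SmI2 (2.5 equiv), THF, HMPA (or cat. NiI2), −78 → 0 °C; aq. NH4Cl
Reagents that add atoms: none
Why: SmI2 reduces the primary C–I bond by two single-electron transfers to a C9 alkylsamarium(III) species, which adds to the Sm(III)-activated isobutyryl carbonyl; the closest known reaction is the intramolecular samarium Barbier cyclisation of ω-iodo ketones to cyclopentanols. The cyclopentane closes in a 5-exo-trig mode at the carbonyl carbon, forming the C8–C9 bond. The new C8 stereocentre is controlled by the adjacent C7 centre: the isopropyl group should turn away from the C6 carbon toward C7–H, and the carbonyl oxygen should lie on the C6–OSi side (six-membered β-alkoxy chelate), giving 8β-OH and 8α-isopropyl. The trans ring fusion is inherited from step 6 and should survive because the Sm(II) conditions are not basic enough to enolise C7–H. The step needs chemoselectivity between the two ketones, which ring size secures, since attack on the C2 carbonyl would give a cyclobutanol.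

**Step 10**
Reactants: 14 6α-[(tert-butyldimethylsilyl)oxy]-8β-hydroxy-1β-methyl-8α-(propan-2-yl)-7αH-bicyclo[5.3.0]decan-2-one
Product: 16 6α-[(tert-butyldimethylsilyl)oxy]-1β-methyl-8α-(propan-2-yl)-8β-[(trimethylsilyl)oxy]-7αH-bicyclo[5.3.0]dec-3-en-2-one, via bis-silyl enol ether 15 (not isolated)
Conditions: TMSOTf (2.5 equiv), Et3N, CH2Cl2, 0 °C; then Pd(OAc)2 (1.1 equiv), MeCN, rt
Reagents that add atoms: trimethylsilyl trifluoromethanesulfonate, C[Si](C)(C)OS(=O)(=O)C(F)(F)F
Why: Saegusa–Ito dehydrogenation, in which enolisation can only go toward C3 because C1 is quaternary; the tertiary alcohol is masked as its TMS ether in the same operation.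

**Step 11**
Reactants: 16 6α-[(tert-butyldimethylsilyl)oxy]-1β-methyl-8α-(propan-2-yl)-8β-[(trimethylsilyl)oxy]-7αH-bicyclo[5.3.0]dec-3-en-2-one
Product: 18 6α-[(tert-butyldimethylsilyl)oxy]-1β,4-dimethyl-8α-(propan-2-yl)-8β-[(trimethylsilyl)oxy]-7αH-bicyclo[5.3.0]dec-3-en-2-one, via silyl enol ether 17 (not isolated)
Conditions: Me2CuLi, TMSCl, THF, −78 °C; then Pd(OAc)2 (1.1 equiv), MeCN, rt
Reagents that add atoms: lithium dimethylcuprate, [Li+].C[Cu-]C
Why: Conjugate addition of the cuprate with silyl trapping, then a second Saegusa–Ito oxidation, converts the enone into the β-methyl enone; the transient C4 centre is destroyed, so its configuration does not matter.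

**Step 12**
Reactants: 18 6α-[(tert-butyldimethylsilyl)oxy]-1β,4-dimethyl-8α-(propan-2-yl)-8β-[(trimethylsilyl)oxy]-7αH-bicyclo[5.3.0]dec-3-en-2-one
Product: 19 6α-[(tert-butyldimethylsilyl)oxy]-1β,4-dimethyl-8α-(propan-2-yl)-8β-[(trimethylsilyl)oxy]-7αH-bicyclo[5.3.0]dec-3-en-2α-ol
Conditions: (S)-2-methyl-CBS-oxazaborolidine, BH3·SMe2, THF/toluene, −40 → −20 °C
Reagents that add atoms: none
Why: CBS reduction under reagent control, with the quaternary C1 as the large and the vinylic C3 as the small substituent, so the (S)-catalyst should deliver hydride to the β-face and give the 2α (pseudo-axial) alcohol.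

**Step 13**
Reactants: 19 6α-[(tert-butyldimethylsilyl)oxy]-1β,4-dimethyl-8α-(propan-2-yl)-8β-[(trimethylsilyl)oxy]-7αH-bicyclo[5.3.0]dec-3-en-2α-ol
Product: 20 6α-[(tert-butyldimethylsilyl)oxy]-3α,4α-epoxy-1β,4β-dimethyl-8α-(propan-2-yl)-8β-[(trimethylsilyl)oxy]-7αH-bicyclo[5.3.0]decan-2α-ol
Conditions: VO(acac)2 (5 mol %), t-BuOOH, CH2Cl2, 0 °C → rt
Reagents that add atoms: tert-butyl hydroperoxide, CC(C)(C)OO
Why: Vanadium-catalysed hydroxyl-directed epoxidation of the cyclic allylic alcohol delivers oxygen syn to the OH group, giving the cis 2α-hydroxy-3α,4α-epoxide.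

**Step 14**
Reactants: 20 6α-[(tert-butyldimethylsilyl)oxy]-3α,4α-epoxy-1β,4β-dimethyl-8α-(propan-2-yl)-8β-[(trimethylsilyl)oxy]-7αH-bicyclo[5.3.0]decan-2α-ol
Product: 21 6α-[(tert-butyldimethylsilyl)oxy]-3α,4α-epoxy-1β,4β-dimethyl-8α-(propan-2-yl)-8β-[(trimethylsilyl)oxy]-7αH-bicyclo[5.3.0]decan-2α-yl acetate
Conditions: Ac2O, DMAP, pyridine, CH2Cl2, rt
Reagents that add atoms: acetic anhydride, CC(=O)OC(C)=O
Why: DMAP-catalysed acetylation of the only free hydroxyl group.

**Step 15**
Reactants: 21 6α-[(tert-butyldimethylsilyl)oxy]-3α,4α-epoxy-1β,4β-dimethyl-8α-(propan-2-yl)-8β-[(trimethylsilyl)oxy]-7αH-bicyclo[5.3.0]decan-2α-yl acetate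
Product: 22 2α-acetoxy-3α,4α-epoxy-1β,4β-dimethyl-8α-(propan-2-yl)-7αH-bicyclo[5.3.0]decane-6α,8β-diol
Conditions: TBAF, AcOH, THF, 0 °C → rt
Reagents that add atoms: none
Why: Buffered fluoride cleaves both silyl ethers, while the acetate and the oxirane should be stable to the nearly neutral conditions.

**Step 16**
Reactants: 22 2α-acetoxy-3α,4α-epoxy-1β,4β-dimethyl-8α-(propan-2-yl)-7αH-bicyclo[5.3.0]decane-6α,8β-diol
Product: 23 2α-acetoxy-3α,4α-epoxy-8β-hydroxy-1β,4β-dimethyl-8α-(propan-2-yl)-7αH-bicyclo[5.3.0]decan-6α-yl 3-methylbutanoate (CNP0137153.1)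
Conditions: 3-methylbutanoic anhydride, DMAP, Et3N, CH2Cl2, 0 °C → rt
Reagents that add atoms: 3-methylbutanoic anhydride, CC(C)CC(=O)OC(=O)CC(C)C
Why: DMAP-catalysed acylation should be selective for the secondary C6 hydroxyl, because the tertiary C8 hydroxyl flanked by isopropyl and the ring fusion does not react under these conditions.

**Compound list**

1 | cyclohepta-1,3-diene | C1=CC=CCCC1 | starting material
2 | 6,7-dioxabicyclo[3.2.2]non-8-ene (meso) | O1O[C@H]2CCC[C@@H]1C=C2 | intermediate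
3 | (S)-4-hydroxycyclohept-2-en-1-one | O=C1CCC[C@H](O)C=C1 | intermediate
4 | (S)-4-[(tert-butyldimethylsilyl)oxy]cyclohept-2-en-1-one | O=C1CCC[C@H](O[Si](C)(C)C(C)(C)C)C=C1 | intermediate
5 | (S)-4-[(tert-butyldimethylsilyl)oxy]-2-iodocyclohept-2-en-1-one | O=C1CCC[C@H](O[Si](C)(C)C(C)(C)C)C=C1I | intermediate
6 | (S)-4-[(tert-butyldimethylsilyl)oxy]-2-methylcyclohept-2-en-1-one | O=C1CCC[C@H](O[Si](C)(C)C(C)(C)C)C=C1C | intermediate
7 | 2-bromo-3-methylbut-1-ene | CC(C)C(Br)=C | starting material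
8 | 3-iodoprop-1-ene (allyl iodide) | C=CCI | starting material
9 | bromomagnesium (3S,4S)-4-[(tert-butyldimethylsilyl)oxy]-2-methyl-3-(3-methylbut-1-en-2-yl)cyclohept-1-en-1-olate | Br[Mg]OC1=C(C)[C@H](C(=C)C(C)C)[C@@H](O[Si](C)(C)C(C)(C)C)CCC1 | intermediate
10 | (2S,3S,4S)-2-allyl-4-[(tert-butyldimethylsilyl)oxy]-2-methyl-3-(3-methylbut-1-en-2-yl)cycloheptan-1-one | O=C1CCC[C@H](O[Si](C)(C)C(C)(C)C)[C@@H](C(=C)C(C)C)[C@]1(C)CC=C | intermediate
11 | (2S,3S,4S)-4-[(tert-butyldimethylsilyl)oxy]-2-methyl-3-(2-methylpropanoyl)-2-(2-oxoethyl)cycloheptan-1-one | O=C1CCC[C@H](O[Si](C)(C)C(C)(C)C)[C@@H](C(=O)C(C)C)[C@]1(C)CC=O | intermediate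
12 | (2S,3S,4S)-4-[(tert-butyldimethylsilyl)oxy]-2-(2-hydroxyethyl)-2-methyl-3-(2-methylpropanoyl)cycloheptan-1-one | O=C1CCC[C@H](O[Si](C)(C)C(C)(C)C)[C@@H](C(=O)C(C)C)[C@]1(C)CCO | intermediate
13 | (2S,3S,4S)-4-[(tert-butyldimethylsilyl)oxy]-2-(2-iodoethyl)-2-methyl-3-(2-methylpropanoyl)cycloheptan-1-one | O=C1CCC[C@H](O[Si](C)(C)C(C)(C)C)[C@@H](C(=O)C(C)C)[C@]1(C)CCI | intermediate
14 | 6α-[(tert-butyldimethylsilyl)oxy]-8β-hydroxy-1β-methyl-8α-(propan-2-yl)-7αH-bicyclo[5.3.0]decan-2-one | O=C1CCC[C@H](O[Si](C)(C)C(C)(C)C)[C@@H]2[C@]1(C)CC[C@@]2(O)C(C)C | intermediate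
15 | 6α-[(tert-butyldimethylsilyl)oxy]-1β-methyl-8α-(propan-2-yl)-2,8β-bis[(trimethylsilyl)oxy]-7αH-bicyclo[5.3.0]dec-2-ene | C[Si](C)(C)OC1=CCC[C@H](O[Si](C)(C)C(C)(C)C)[C@@H]2[C@]1(C)CC[C@@]2(O[Si](C)(C)C)C(C)C | intermediate
16 | 6α-[(tert-butyldimethylsilyl)oxy]-1β-methyl-8α-(propan-2-yl)-8β-[(trimethylsilyl)oxy]-7αH-bicyclo[5.3.0]dec-3-en-2-one | O=C1C=CC[C@H](O[Si](C)(C)C(C)(C)C)[C@@H]2[C@]1(C)CC[C@@]2(O[Si](C)(C)C)C(C)C | intermediate
17 | 6α-[(tert-butyldimethylsilyl)oxy]-1β,4-dimethyl-8α-(propan-2-yl)-2,8β-bis[(trimethylsilyl)oxy]-7αH-bicyclo[5.3.0]dec-2-ene (either C4 epimer) | C[Si](C)(C)OC1=CC(C)C[C@H](O[Si](C)(C)C(C)(C)C)[C@@H]2[C@]1(C)CC[C@@]2(O[Si](C)(C)C)C(C)C | intermediate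
18 | 6α-[(tert-butyldimethylsilyl)oxy]-1β,4-dimethyl-8α-(propan-2-yl)-8β-[(trimethylsilyl)oxy]-7αH-bicyclo[5.3.0]dec-3-en-2-one | O=C1C=C(C)C[C@H](O[Si](C)(C)C(C)(C)C)[C@@H]2[C@]1(C)CC[C@@]2(O[Si](C)(C)C)C(C)C | intermediate
19 | 6α-[(tert-butyldimethylsilyl)oxy]-1β,4-dimethyl-8α-(propan-2-yl)-8β-[(trimethylsilyl)oxy]-7αH-bicyclo[5.3.0]dec-3-en-2α-ol | O[C@@H]1C=C(C)C[C@H](O[Si](C)(C)C(C)(C)C)[C@@H]2[C@]1(C)CC[C@@]2(O[Si](C)(C)C)C(C)C | intermediate
20 | 6α-[(tert-butyldimethylsilyl)oxy]-3α,4α-epoxy-1β,4β-dimethyl-8α-(propan-2-yl)-8β-[(trimethylsilyl)oxy]-7αH-bicyclo[5.3.0]decan-2α-ol | O[C@@H]1[C@@H]2O[C@]2(C)C[C@H](O[Si](C)(C)C(C)(C)C)[C@@H]2[C@]1(C)CC[C@@]2(O[Si](C)(C)C)C(C)C | intermediate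
21 | 6α-[(tert-butyldimethylsilyl)oxy]-3α,4α-epoxy-1β,4β-dimethyl-8α-(propan-2-yl)-8β-[(trimethylsilyl)oxy]-7αH-bicyclo[5.3.0]decan-2α-yl acetate | CC(=O)O[C@@H]1[C@@H]2O[C@]2(C)C[C@H](O[Si](C)(C)C(C)(C)C)[C@@H]2[C@]1(C)CC[C@@]2(O[Si](C)(C)C)C(C)C | intermediate
22 | 2α-acetoxy-3α,4α-epoxy-1β,4β-dimethyl-8α-(propan-2-yl)-7αH-bicyclo[5.3.0]decane-6α,8β-diol | CC(=O)O[C@@H]1[C@@H]2O[C@]2(C)C[C@H](O)[C@@H]2[C@]1(C)CC[C@@]2(O)C(C)C | intermediate
23 | 2α-acetoxy-3α,4α-epoxy-8β-hydroxy-1β,4β-dimethyl-8α-(propan-2-yl)-7αH-bicyclo[5.3.0]decan-6α-yl 3-methylbutanoate (CNP0137153.1) | CC(=O)O[C@@H]1[C@@H]2O[C@]2(C)C[C@H](OC(=O)CC(C)C)[C@@H]2[C@]1(C)CC[C@@]2(O)C(C)C | target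

**Step count and risks**

Total step count: 16. Longest linear sequence: 16 steps (1 → 23; 7 and 8 are purchased).

Steps most likely to fail:

Step 6. The conjugate addition of the branched alkenyl copper species to the α-methyl enone may be slow, and the hindered enolate may undergo O-allylation or proton exchange, which would erode conversion and the trans,trans selectivity. The fallback sets out from 6: the same copper-mediated addition of the Grignard reagent from 7 is run, but the enolate is trapped on oxygen with allyl chloroformate to give allyl (3S,4S)-4-[(tert-butyldimethylsilyl)oxy]-2-methyl-3-(3-methylbut-1-en-2-yl)cyclohept-1-en-1-yl carbonate F1. Pd(PPh3)4 in THF then effects a decarboxylative Tsuji allylation, in which the π-allyl palladium electrophile should attack the regiodefined enolate anti to the C3 substituent, and the route is rejoined at 10.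

Step 9. Ketyl formation or reduction at either carbonyl, or protonation of the alkylsamarium before it cyclises, may compete, and facial control at the ketone may be incomplete. The fallback sets out from 10: ring-closing metathesis with the second-generation Grubbs catalyst (CH2Cl2, 40 °C) should give the trans-fused cyclopentene 6α-[(tert-butyldimethylsilyl)oxy]-1β-methyl-8-(propan-2-yl)-7αH-bicyclo[5.3.0]dec-8-en-2-one F2. NBS in aqueous THF should then form the bromonium ion on the face away from the C1 methyl and the C6 carbon, with water opening it anti at the tertiary carbon to give 9α-bromo-6α-[(tert-butyldimethylsilyl)oxy]-8β-hydroxy-1β-methyl-8α-(propan-2-yl)-7αH-bicyclo[5.3.0]decan-2-one F3. Bu3SnH/AIBN removes the bromine and the route is rejoined at 14.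

Step 12. Facial selectivity may be poor, because the catalyst has to deliver hydride syn to the pseudo-axial C1 methyl group, against the substrate's own bias. The fallback sets out from 18: Luche reduction (NaBH4, CeCl3, MeOH, −78 °C) should follow the substrate bias, with hydride entering from the open α-face, to give the epimeric 6α-[(tert-butyldimethylsilyl)oxy]-1β,4-dimethyl-8α-(propan-2-yl)-8β-[(trimethylsilyl)oxy]-7αH-bicyclo[5.3.0]dec-3-en-2β-ol F4. Mitsunobu inversion (4-nitrobenzoic acid, PPh3, DIAD, toluene) should give 6α-[(tert-butyldimethylsilyl)oxy]-1β,4-dimethyl-8α-(propan-2-yl)-8β-[(trimethylsilyl)oxy]-7αH-bicyclo[5.3.0]dec-3-en-2α-yl 4-nitrobenzoate F5, and methanolysis (K2CO3, MeOH) rejoins the route at 19.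

**Further compounds**

F1 | step 6 | allyl (3S,4S)-4-[(tert-butyldimethylsilyl)oxy]-2-methyl-3-(3-methylbut-1-en-2-yl)cyclohept-1-en-1-yl carbonate | C=CCOC(=O)OC1=C(C)[C@H](C(=C)C(C)C)[C@@H](O[Si](C)(C)C(C)(C)C)CCC1
F2 | step 9 | 6α-[(tert-butyldimethylsilyl)oxy]-1β-methyl-8-(propan-2-yl)-7αH-bicyclo[5.3.0]dec-8-en-2-one | O=C1CCC[C@H](O[Si](C)(C)C(C)(C)C)[C@@H]2[C@]1(C)CC=C2C(C)C
F3 | step 9 | 9α-bromo-6α-[(tert-butyldimethylsilyl)oxy]-8β-hydroxy-1β-methyl-8α-(propan-2-yl)-7αH-bicyclo[5.3.0]decan-2-one | O=C1CCC[C@H](O[Si](C)(C)C(C)(C)C)[C@@H]2[C@]1(C)C[C@@H](Br)[C@@]2(O)C(C)C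
F4 | step 12 | 6α-[(tert-butyldimethylsilyl)oxy]-1β,4-dimethyl-8α-(propan-2-yl)-8β-[(trimethylsilyl)oxy]-7αH-bicyclo[5.3.0]dec-3-en-2β-ol | O[C@H]1C=C(C)C[C@H](O[Si](C)(C)C(C)(C)C)[C@@H]2[C@]1(C)CC[C@@]2(O[Si](C)(C)C)C(C)C
F5 | step 12 | 6α-[(tert-butyldimethylsilyl)oxy]-1β,4-dimethyl-8α-(propan-2-yl)-8β-[(trimethylsilyl)oxy]-7αH-bicyclo[5.3.0]dec-3-en-2α-yl 4-nitrobenzoate | O=C(O[C@@H]1C=C(C)C[C@H](O[Si](C)(C)C(C)(C)C)[C@@H]2[C@]1(C)CC[C@@]2(O[Si](C)(C)C)C(C)C)c1ccc(cc1)[N+](=O)[O-]
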